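The earlier runs and the new flask are calculated on assumed constants; noise was put on by code.

The ratio I watch is reagent charged per left-handed substrate charged, 1.20 equivalents in this flask.

| flask | left-handed substrate | right-handed substrate | reagent | catalyst | remark | time |
|---|---|---|---|---|---|---|
| Saturday's | 0.099 M | 0.099 M | 0.080 M | 2.5 mM | run made earlier |  |
| Thursday's | 0.099 M | 0.099 M | 0.18 M | 2.5 mM | run made earlier |  |
| Tuesday's | 0.050 M | 0.050 M | 0.119 M | 2.5 mM | run made earlier |  |
| flask | 0.099 M | 0.099 M | 0.119 M | 2.5 mM |  | 4.0 h |

| run | time / h | right-handed substrate / % | left-handed substrate / % | left-handed product / % |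
|---|---|---|---|---|
| Saturday's | 0.417 | 47.9 | 29.7 | 21.2 |
| Saturday's | 0.833 | 47.3 | 26.6 | 24.2 |
| Saturday's | 2.00 | 46.9 | 25.0 | 26.3 |
| Saturday's | 5.00 | 47.7 | 23.3 | 29.3 |
| Thursday's | 0.667 | 44.0 | 12.9 | 36.7 |
| Thursday's | 1.50 | 44.1 | 9.2 | 38.4 |
| Thursday's | 3.00 | 42.4 | 9.8 | 41.4 |
| Thursday's | 5.00 | 40.5 | 8.4 | 41.2 |
| Tuesday's | 0.667 | 44.4 | 14.3 | 36.1 |
| Tuesday's | 1.50 | 43.3 | 9.1 | 37.9 |
| Tuesday's | 3.00 | 40.5 | 5.5 | 44.2 |
| Tuesday's | 5.00 | 39.8 | 4.4 | 46.9 |

(standard deviation of a reading: 1 percentage point)

* whether the excess of right-handed substrate over left-handed substrate among what is left of the two reaches 99% by 4.0 h (no / yes)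
* the highest excess of right-handed substrate over left-handed substrate among what is left of the two up to 4.0 h

- catalyst is single-handed; left-handed substrate and right-handed substrate are mirror images of each other, charged as a racemate, each of them at the stated concentration
- the earlier runs were read with a standard deviation of 1 percentage point

Write L for left-handed substrate and S for right-handed substrate, each charged as half of the total, and call ln(L charged / L left) the depth. At the last readings, depth per equivalent of reagent is 0.945 on Saturday, 0.981 on Thursday and 1.02 on Tuesday, though Tuesday has half the substrate. Their mean is 0.982, and this g, the depth per equivalent, is what I carry.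

Tuesday's last pair gives a selectivity factor, ln(L fraction left)/ln(S fraction left), of 10.7, as a reading. So I estimate for this flask a depth of 1.18, L at 15.4%, S at 44.8%, and an excess (S−L)/(S+L) of 48.9%, far below 99%.

The weak link is time: those readings stand at 5.00 h, but the flask stops at 4.0 h. Reforged on Thursday's and Tuesday's readings at 3.00 h, g is 0.912, the depth 1.10, and the excess 45.9%. I commit to a top between these two, and to no.

The forecast says no and 46%, on different grounds, a fitted exposure of the catalyst; its excess “rises monotonically and never approaches” the level.

The flask gives no and a top of 49.3%.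

    reagent ⇌ dormant form (K = 0.970, k = 0.0220 min⁻¹)
    2 reagent → homo dimer (k = 0.540 M⁻¹ min⁻¹)
    reagent + catalyst + right-handed substrate → catalyst + right-handed product (k = 42.0 M⁻² min⁻¹)
    reagent + catalyst + left-handed substrate → catalyst + left-handed product (k = 470 M⁻² min⁻¹)

In the flask, half of the left-handed turnover up to 4.0 h was done by 0.0855 h, and by 0.400 h reagent stood at 6.23% of its charge, with 0.0193 M of homo dimer formed. Then the dormant form shrank from 0.0105 M to 5.44 × 10⁻⁴ M while left-handed substrate crept from 22.0% to 15.3% at 4.00 h, with catalyst at 100%, which puts g at 0.987 here. For the neighbour with 0.30 M of reagent, g gives a top of 87.4%, and that flask reaches 87.9%.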